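The free enzyme of this flask turns starting material, the limiting reagent at 0.10 M against 0.400 M of second substrate, into target, and the readings show target falling again.

the same everywhere: starting material 0.10 M
- dawn: second substrate 0.20 M; free enzyme 20 µM; run made earlier
- spring: second substrate 0.80 M; free enzyme 20 µM; run made earlier
- winter: second substrate 0.40 M; free enzyme 40 µM; run made earlier
- flask: second substrate 0.400 M; free enzyme 20 µM; time 15 d

| run | time / d | target / % | starting material / % |
|---|---|---|---|
| dawn | 0.167 | 22 | 54 |
| dawn | 0.417 | 14 | 12 |
| dawn | 1.04 | 1 | 3 |
| dawn | 2.50 | 0 | 0 |
| dawn | 6.00 | 1 | 0 |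
| dawn | 15.0 | 0 | 1 |
| spring | 0.167 | 23 | 49 |
| spring | 0.417 | 11 | 4 |
| spring | 1.04 | 0 | 4 |
| spring | 2.50 | 1 | 0 |
| spring | 6.00 | 0 | 0 |
| spring | 15.0 | 0 | 0 |
| winter | 0.167 | 35 | 15 |
| winter | 0.500 | 5 | 1 |
| winter | 1.67 | 0 | 0 |
| winter | 5.00 | 0 | 2 |
| winter | 15.0 | 0 | 0 |

(each reading ± 1.5 percentage points)

- candidate steps: starting material + free enzyme <-> first complex; first complex -> loaded enzyme + first product; second substrate + loaded enzyme <-> second complex; second complex -> free enzyme + target; target -> over-reaction product

1. the moment within 15 d at which there is most target
2. the amount of target, in percent of the starting material charged, at that time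

The bench habit is to wait until starting material has faded and then collect the product. In the dawn run that means 1.04 d, where starting material reads 3% but target reads 1%. The habit assumes that target outlasts its formation, so its lifetime has to be measured.

The enzyme charge is 0.0200% of the starting-material charge, so what is neither starting material nor target counts as over-reaction product: 74.0% at 0.417 d in the dawn run. Dividing this by the area under the target readings, joined by straight lines from zero, gives a loss constant k = 11.7 d⁻¹. The time in which unfed target halves, its half-life h, is then 0.0594 d.

Here is the border of the habit: the first dawn reading lies 2.81 half-lives out, later than h, with 54% of starting material still unconsumed.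

For the flask, the dawn and spring runs bracket its second substrate at the same enzyme charge. Their mean consumption up to 0.417 d gives a feed r = 2.21 d⁻¹, as a fraction of the charge. Target peaks where feed equals loss, so my reckoning gives r/k = 18.9%. In 3 half-lives target closes 87.5% of its gap to that balance, which places the peak near 0.178 d.

The forecast, which reads the runs as “a ping-pong enzyme with near-saturating second substrate, followed by a fast first-order loss of target”, gives 21.5% at 0.19 d, a higher peak than this reckoning.

The flask gives 21.7% at 0.199 d.

    starting material + free enzyme ⇌ first complex (K = 19.0 M⁻¹, k = 390 M⁻¹ s⁻¹)
    first complex → loaded enzyme + first product (k = 0.450 s⁻¹)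
    second substrate + loaded enzyme ⇌ second complex (K = 16.0 M⁻¹, k = 22.0 M⁻¹ s⁻¹)
    second complex → free enzyme + target (k = 0.610 s⁻¹)
    target → over-reaction product (k = 1.30 × 10⁻⁴ s⁻¹)

Counted in the h read from the dawn run, the peak of the flask lies about 3.35 such half-lives out, with starting material still at 43.0%, and target is down to 14.0% by 0.398 d. Target stands this low in part because of the step to over-reaction product: the same flask run without that step peaks at 100% instead of 21.7%. Applied to the neighbour flask, charged with 0.040 M of starting material and peaking at 31.0%, the h read from the dawn run estimates the feed at the peak at about 0.145 M d⁻¹, against about 0.253 M d⁻¹ in the flask.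

Readings and results come from a simulation for substances that don't exist, noise included.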